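The data were computed with made-up constants, noise included.

The last blue reading, at 4.00 min, was where I started on the new flasks.

in all of them: solid substrate 0.33 M

| run | first nucleophile | second nucleophile | remark | time |
|---|---|---|---|---|
| blue | 0.198 M | 0.198 M | run made earlier |  |
| grey | 0.30 M | 0.198 M | run made earlier |  |
| Saturday's | 0.198 M | 0.198 M | everything together at the start | 6.0 min |
| Thursday's | 0.198 M | 0.198 M (fed, over 5.0 min) | all else is in the flask from the start; the feed brings no volume worth counting | 6.0 min |
| Tuesday's | 0.198 M (in portions, 2, over 5.0 min) | 0.198 M | first portion at the start, last at 5.0 min | 6.0 min |
| Monday's | 0.198 M (fed, over 5.0 min) | 0.198 M | all else is in the flask from the start; the feed brings no volume worth counting | 6.0 min |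

blue run (percent of the solid substrate charged)

| time / min | solvolysis product / % | target / % |
|---|---|---|
| 0.500 | 1 | 0 |
| 1.00 | 3 | 2 |
| 1.50 | 2 | 9 |
| 2.00 | 7 | 16 |
| 2.50 | 18 | 11 |
| 3.00 | 25 | 13 |
| 4.00 | 26 | 16 |

grey run (percent of the solid substrate charged)

| time / s | solvolysis product / % | target / % |
|---|---|---|
| 10.0 | 0 | 0 |
| 15.0 | 1 | 2 |
| 20.0 | 0 | 4 |
| 25.0 | 5 | 0 |
| 30.0 | 1 | 6 |
| 40.0 | 0 | 3 |

(each reading ± 2 percentage points)

- solid substrate is a solid; its amount is given per volume of the solution
- what was read earlier has a scatter of 2 percentage points, one standard deviation
- at the start none of the solid substrate is in solution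

- the flask that comes out highest in amount of solvolysis product, in percent of the solid substrate charged, or "all alike" when all lie within 1.5 percentage points (Saturday's / Thursday's / Tuesday's / Monday's / all alike)
- solvolysis product at the end, in percent of the solid substrate charged, Saturday's
- solvolysis product at the end, in percent of the solid substrate charged, Thursday's
- solvolysis product at the end, in percent of the solid substrate charged, Tuesday's
- solvolysis product at the end, in percent of the solid substrate charged, Monday's

The last two blue readings, at 3.00 min and 4.00 min, put solvolysis product at 25% and 26% and target at 13% and 16%, so their sum averaged 40.0%, each reading carrying 2 percentage points of scatter. The missing 60.0% matched the second nucleophile's charge, 60.0% of the solid substrate. I therefore took the second nucleophile, the limiting reagent of its own capture at 0.198 M against 0.33 M, to use its whole charge. What stays beyond its reach I called the overhang, one minus that ratio: 40.0%. The overhang rests on that whole charge being used, which the feed of second nucleophile on Thursday's might not allow.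

I pictured two extremes. In the first I gave the overhang to target and reckoned solvolysis product as nil; in the second, with no first nucleophile, I gave solvolysis product the whole 40.0%. The blue run read between them, with target averaging 14.5% over those two readings.

Tuesday's puts half the first nucleophile in at the start, and the other portion comes at 5.0 min, later than the last blue reading, by which the blue solvolysis product read 26% after 25% a reading earlier. My first round for Tuesday's scaled the blue target to that first portion, giving target 7.25%. Taking that from the overhang left solvolysis product 32.8%; going round again, the solid substrate charge still stood above the second nucleophile charge, so I kept the overhang.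

The forecast chose Thursday's, with Saturday's 26%, Thursday's 33%, Tuesday's 20% and Monday's 17%, holding for Tuesday's that “only half the first nucleophile acts”. I differed there, at 32.8%, and had no figure of my own for the fed flasks.

The flasks gave Thursday's highest: Saturday's 24.7%, Thursday's 33.7%, Tuesday's 31.7%, Monday's 18.3%.

    starting material → intermediate (k = 0.0380 s⁻¹)
    first nucleophile + intermediate → target (k = 29.0 M⁻¹ s⁻¹)
    second nucleophile + intermediate → other capture product (k = 150 M⁻¹ s⁻¹)
    intermediate → solvolysis product (k = 0.250 s⁻¹)
    starting material + target → side product (k = 0.0160 M⁻¹ s⁻¹)
    first nucleophile → decomposed reagent (k = 0.0160 s⁻¹)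
    solid substrate ⇌ starting material, rate k7*(cs7 - [starting material]) while solid is left; crystals form when [starting material] > cs7 (solubility = 0.0900 M, k = 0.0810 s⁻¹)

At a full charge of each nucleophile, the pseudo-first-order capture of intermediate by second nucleophile stands at 29.7 s⁻¹, faster than 5.74 s⁻¹ for first nucleophile and 0.25 s⁻¹ for solvolysis. Tuesday's ended with other capture product 60.0% and second nucleophile 0% of its charge, while target, solvolysis product and side product, each of the last counted as two, summed to 40.0% against the overhang of 40.0%. A neighbour of Monday's charged with 0.079 M of second nucleophile has an overhang of 76.1%, and the same three products there summed to 76.1%.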